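**Plan**

- Retrosynthesis: the lactone C12–O8 bond and the two exocyclic methylenes (C11=C13, C4=C15) are cut first, leaving allyl groups on C7 and C5. The oxirane O–C1 bond is traced back to a C1–C2 acetaldehyde arm held as a lactol on O9. Then C7–C11 (enolate allylation), C1–C10 (radical closure from an O9 bromoacetal), C5–C4 (Stille coupling) and C10–CH3 (cuprate) are cut, arriving at the enone made from (−)-quinic acid.
- Forward order: carbocycle from quinic acid, C10 methyl, C5 allyl, O9 tether, tetrahydrofuran acetal ring with the C1–C10 bond (key step), C7 allyl, C6 ester, oxirane ring, lactone ring last.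
- Feature used: the C9 hydroxyl and the C1–C2 unit on the neighbouring quaternary C10 sit on the same ring face, and O8/O9 form a cis-diol, so C1–C2 can be delivered to C10 from O9.
- Stereochemistry: C8 and C9 come from quinic acid; C10 and C5 are set in the key step; C7 by allylation trans to O8; C6 by equatorial hydride attack; C1 by amine-catalysed chlorination followed by inversion.

Key step: step 12

**Remarks (assumptions on the chemistry)**

- Ring atoms carry the target numbering throughout (ring C5–C10; C1–C2 on C10; C4, C3, C15 on C5; C11–C13 on C7). α is the ring face of O8 and O9, β the face of the C10 methyl. In the cyclohexenones 6–16 the locants 1–6 correspond to C6, C5, C10, C9, C8, C7.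
- Acetal, lactol, trioxolane and Mannich-base carbons written without configuration are epimer mixtures that converge later.
- (2R,5R)-2,5-Diphenylpyrrolidine is assumed to deliver chlorine to the same enamine face as with simple alkanals, which corresponds to the (1S)-chloride needed here.

**Route**

Step 1
Reactants: 1 (−)-quinic acid
Product: 2 3,4-O-isopropylidene-1,5-quinide
Conditions: 2,2-dimethoxypropane, TsOH·H2O (cat.), acetone, reflux
Reagents that add atoms: 2,2-dimethoxypropane, COC(C)(C)OC
Why: Acid-catalysed ketalisation of the cis-diol with concomitant γ-lactonisation of the carboxyl onto the hydroxyl cis to it, which leaves the ring oxygens differentiated.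

Step 2
Reactants: 2 3,4-O-isopropylidene-1,5-quinide
Product: 3 acetonide triol (1-hydroxymethyl-cyclohexane-1,3-diol carrying the 4,5-acetonide)
Conditions: NaBH4, EtOH, 0 °C → rt
Reagents that add atoms: none
Why: Borohydride reduction of the strained bicyclic γ-lactone to the primary alcohol exposes a terminal 1,2-diol without touching the stereocentres.

Step 3
Reactants: 3 acetonide triol
Product: 4 3-hydroxy-4,5-(isopropylidenedioxy)cyclohexanone
Conditions: NaIO4, pH 7 phosphate buffer/THF, 0 °C
Reagents that add atoms: none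
Why: Periodate glycol cleavage removes the former carboxyl carbon and leaves the ring ketone, the secondary hydroxyl having no free vicinal partner.

Step 4
Reactants: 4 3-hydroxy-4,5-(isopropylidenedioxy)cyclohexanone
Product: 6 (4S,5R)-4,5-(isopropylidenedioxy)cyclohex-2-en-1-one, via 3-O-mesylate 5 (not isolated)
Conditions: MsCl, Et3N, CH2Cl2, 0 °C → rt
Reagents that add atoms: methanesulfonyl chloride, CS(=O)(=O)Cl (retained in 5 only)
Why: Mesylation of the β-hydroxy ketone and E1cB elimination in the same flask give the enone with C8 and C9 untouched.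

Step 5
Reactants: 6 (4S,5R)-4,5-(isopropylidenedioxy)cyclohex-2-en-1-one
Product: 7 trimethylsilyl enol ether of the 3-methyl ketone (methyl trans to the neighbouring acetonide oxygen)
Conditions: Me2CuLi (from MeLi and CuI), TMSCl, Et2O/THF, −78 °C; Et3N, aq. NaHCO3
Reagents that add atoms: lithium dimethylcuprate, [Li+].C[Cu-]C; chlorotrimethylsilane, C[Si](C)(C)Cl
Why: TMSCl-accelerated cuprate conjugate addition anti to the acetonide places the future C10 methyl and traps the enolate regiospecifically; the new centre is erased in step 6.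

Step 6
Reactants: 7 trimethylsilyl enol ether
Product: 8 (4S,5R)-4,5-(isopropylidenedioxy)-3-methylcyclohex-2-en-1-one
Conditions: Pd(OAc)2 (10 mol %), O2 (1 atm), DMSO, rt
Reagents that add atoms: none
Why: Saegusa–Ito oxidation, in which the palladium enolate at C5 loses the C10 hydrogen by β-hydride elimination and restores the enone now bearing the methyl group.

Step 7
Reactants: 8 (4S,5R)-4,5-(isopropylidenedioxy)-3-methylcyclohex-2-en-1-one
Product: 9 (4S,5R)-2-iodo-4,5-(isopropylidenedioxy)-3-methylcyclohex-2-en-1-one
Conditions: I2, pyridine, CH2Cl2, rt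
Reagents that add atoms: iodine, II
Why: Pyridine-mediated α-iodination of the enone (conjugate addition of pyridine, iodination of the enolate, elimination) functionalises C5 and no other position.

Step 8
Reactants: 9 (4S,5R)-2-iodo-4,5-(isopropylidenedioxy)-3-methylcyclohex-2-en-1-one; 10 allyltributylstannane
Product: 11 (4S,5R)-2-allyl-4,5-(isopropylidenedioxy)-3-methylcyclohex-2-en-1-one
Conditions: Pd2(dba)3 (2.5 mol %), AsPh3, CuI (10 mol %), NMP, 50 °C
Reagents that add atoms: allyltributylstannane (10), C=CC[Sn](CCCC)(CCCC)CCCC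
Why: Stille cross-coupling of the α-iodoenone fixes the C5–C4 bond before the ring ketone ever has to be enolised toward C5.

Step 9
Reactants: 11 (4S,5R)-2-allyl-4,5-(isopropylidenedioxy)-3-methylcyclohex-2-en-1-one
Product: 12 (4S,5R)-2-allyl-4,5-dihydroxy-3-methylcyclohex-2-en-1-one
Conditions: TFA/H2O (4:1), 0 °C
Reagents that add atoms: none
Why: Acid-catalysed acetonide hydrolysis, kept cold and short so that the β-hydroxy enone does not dehydrate toward a phenol.

Step 10
Reactants: 12 (4S,5R)-2-allyl-4,5-dihydroxy-3-methylcyclohex-2-en-1-one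
Product: 13 (4S,5R)-2-allyl-5-(tert-butyldimethylsilyloxy)-4-hydroxy-3-methylcyclohex-2-en-1-one
Conditions: TBSCl (1.05 equiv), imidazole, DMF, −20 °C
Reagents that add atoms: tert-butyldimethylsilyl chloride, CC(C)(C)[Si](C)(C)Cl
Why: Sterically controlled monosilylation should favour the equatorial O8 hydroxyl next to a CH2 group over the pseudoaxial allylic O9 hydroxyl flanked by the methyl-bearing C10.

Step 11
Reactants: 13 (4S,5R)-2-allyl-5-(tert-butyldimethylsilyloxy)-4-hydroxy-3-methylcyclohex-2-en-1-one; 14 ethyl vinyl ether; 15 N-bromosuccinimide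
Product: 16 O9 bromoacetal: (4S,5R)-2-allyl-4-(2-bromo-1-ethoxyethoxy)-5-(tert-butyldimethylsilyloxy)-3-methylcyclohex-2-en-1-one
Conditions: NBS, ethyl vinyl ether (excess), CH2Cl2, −40 → 0 °C
Reagents that add atoms: ethyl vinyl ether (14), C=COCC; N-bromosuccinimide (15), O=C1CCC(=O)N1Br
Why: Bromoacetalisation, in which NBS converts the vinyl ether into a β-bromo oxocarbenium ion that the O9 hydroxyl captures far faster than NBS reacts with the allyl group.

Step 12
Reactants: 16 O9 bromoacetal
Product: 17 cis-fused bicyclic acetal ketone: 5β-allyl-8α-(tert-butyldimethylsilyloxy)-10β-methylcyclohexan-6-one fused at C9–C10 to a 2-ethoxytetrahydrofuran (O9 and C1 both α)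
Conditions: Bu3SnH (syringe pump), AIBN (cat.), benzene (high dilution), 80 °C
Reagents that add atoms: none
Why: Bu3Sn• abstracts bromine from 16 to give the primary radical at C1, which closes 5-exo-trig onto C10, the β-carbon of the C6 enone, forming the C1–C10 bond and the tetrahydrofuran acetal ring O9–C2–C1–C10–C9; the tertiary α-keto radical at C5 is then reduced by Bu3SnH, which carries the chain. The closest known reaction type is the Ueno–Stork bromoacetal cyclisation of cyclic allylic alcohols onto a methyl-bearing alkene carbon, here accelerated by the enone. The five-membered ring can only be cis-fused to the cyclohexane, so C1 enters C10 on the O9 (α) face and the methyl is forced β; the C9 configuration that dictates this comes from quinic acid. The C5 centre is set by hydrogen-atom transfer anti to the pseudoaxial C10 methyl, which places the allyl group equatorial (β), also the thermodynamically preferred epimer. The step needs 5-exo attack at C10 to win over 6-endo attack at C5 and over premature reduction of the C1 radical; the polarity match between the nucleophilic radical and the enone β-carbon secures the first, high dilution with slow stannane addition the second.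

Step 13
Reactants: 17 cis-fused bicyclic acetal ketone; 18 allyl iodide
Product: 20 5β,7β-diallyl bicyclic acetal ketone, via lithium enolate 19 (not isolated)
Conditions: LiN(i-Pr)2 (commercial solution), THF, −78 °C; then allyl iodide, DMPU, −78 → −40 °C
Reagents that add atoms: allyl iodide (18), C=CCI; lithium diisopropylamide, [Li]N(C(C)C)C(C)C (lithium retained in 19 only)
Why: Kinetic enolate alkylation, in which only the C7 methylene is deprotonated (C5 is a hindered methine) and the allyl group enters trans to the neighbouring 8α-silyloxy group to give the equatorial 7β epimer, the equatorial C8–O bond being poorly aligned for β-elimination.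

Step 14
Reactants: 20 5β,7β-diallyl bicyclic acetal ketone
Product: 21 6β-alcohol (axial hydroxyl)
Conditions: LiBH(s-Bu)3 (L-Selectride), THF, −78 °C; H2O
Reagents that add atoms: none
Why: Bulky trialkylborohydride reduction by equatorial attack, the axial trajectory being closed by the axial C10 methyl, should give the axial 6β-alcohol cis to both allyl groups.

Step 15
Reactants: 21 6β-alcohol; 22 isobutyryl chloride
Product: 23 6β-isobutyrate
Conditions: isobutyryl chloride, DMAP, Et3N, CH2Cl2, 40 °C
Reagents that add atoms: isobutyryl chloride (22), CC(C)C(=O)Cl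
Why: DMAP-catalysed acylation of the only free hydroxyl, with the acylpyridinium ion overcoming the hindrance of the axial position.

Step 16
Reactants: 23 6β-isobutyrate
Product: 24 lactol diol (2-hydroxytetrahydrofuran on O9; free 8α-hydroxyl)
Conditions: 2 M aq. HCl, THF, rt
Reagents that add atoms: water, O
Why: Aqueous acid hydrolysis of the mixed cyclic acetal to the lactol with simultaneous cleavage of the silyl ether, conditions under which the ester and the allyl groups are inert.

Step 17
Reactants: 24 lactol diol
Product: 26 (1S)-chlorohydrin triol (C10 carries CHCl–CH2OH), via (1S)-chloro lactol 25 (not isolated)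
Conditions: NCS, (2R,5R)-2,5-diphenylpyrrolidine (20 mol %), CH2Cl2, 0 °C → rt; then NaBH4, MeOH, 0 °C
Reagents that add atoms: N-chlorosuccinimide, O=C1CCC(=O)N1Cl
Why: Enamine-catalysed α-chlorination of the aldehyde tautomer of the lactol, a reaction type established for aldehydes with a quaternary β-carbon, in which the C2-symmetric amine shields one enamine face so that chlorine should enter C1 to give the (1S) centre, and borohydride reduces the chloro aldehyde before it can epimerise.

Step 18
Reactants: 26 (1S)-chlorohydrin triol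
Product: 27 (1R)-oxirane: 5β,7β-diallyl-6β-isobutyryloxy-10β-methyl-10α-oxiranylcyclohexane-8α,9α-diol
Conditions: KOt-Bu, THF, 0 °C
Reagents that add atoms: none
Why: Intramolecular Williamson closure (3-exo-tet) of the C2 alkoxide onto C1 with inversion gives the (R)-oxirane, oxetane formation from O9 being far slower.

Step 19
Reactants: 27 (1R)-oxirane
Product: 29 aldehyde lactol (C5 arm CH2–CHO; C7 arm closed on O8 as trans-fused γ-lactol), via bis-ozonide 28 (not isolated)
Conditions: O3, CH2Cl2, −78 °C; then PPh3, −78 °C → rt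
Reagents that add atoms: ozone, [O-][O+]=O
Why: Ozonolysis with reductive work-up cleaves both terminal alkenes; the C12 aldehyde is captured by the adjacent equatorial O8 hydroxyl, whereas the C3 aldehyde has no hydroxyl within reach.

Step 20
Reactants: 29 aldehyde lactol; 30 dimethylmethyleneiminium iodide (Eschenmoser's salt)
Product: 32 α-methylene lactol carrying the C5 acrolein, via bis-Mannich base 31 (not isolated)
Conditions: Eschenmoser's salt, Et3N, CH2Cl2, rt
Reagents that add atoms: dimethylmethyleneiminium iodide (30), C=[N+](C)C.[I-]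
Why: Mannich reaction at both aldehyde α-methylene groups (C4 and C11) followed by β-elimination of dimethylamine, the lactol reacting through its open hydroxy-aldehyde tautomer and reclosing afterwards.

Step 21
Reactants: 32 α-methylene lactol carrying the C5 acrolein
Product: 33 CNP0496100.1
Conditions: MnO2 (activated, excess), CH2Cl2, rt
Reagents that add atoms: none
Why: MnO2 oxidation of the allylic hemiacetal C–H gives the α-methylene-γ-lactone and leaves the unactivated C9 hydroxyl, the enal, the oxirane and the ester untouched.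

**Compound list**

1 | (−)-quinic acid | C1[C@H]([C@@H]([C@@H](C[C@@]1(O)C(=O)O)O)O)O | starting material
2 | 3,4-O-isopropylidene-1,5-quinide | C1[C@@H]2[C@H]3[C@@H](C[C@@]1(O)C(=O)O2)OC(C)(C)O3 | intermediate
3 | acetonide triol (lactone of 2 reduced to CH2OH) | C1[C@@H](O)[C@H]2[C@@H](C[C@@]1(O)CO)OC(C)(C)O2 | intermediate
4 | 3-hydroxy-4,5-(isopropylidenedioxy)cyclohexanone (3-OH trans to O4) | C1[C@@H](O)[C@H]2[C@@H](CC1=O)OC(C)(C)O2 | intermediate
5 | 3-O-mesylate of 4 | C1[C@@H](OS(C)(=O)=O)[C@H]2[C@@H](CC1=O)OC(C)(C)O2 | intermediate (not isolated)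
6 | (4S,5R)-4,5-(isopropylidenedioxy)cyclohex-2-en-1-one | O=C1C=C[C@@H]2OC(C)(C)O[C@@H]2C1 | intermediate
7 | 1-(trimethylsilyloxy)-3-methyl-4,5-(isopropylidenedioxy)cyclohex-1-ene, methyl trans to O4 | C[Si](C)(C)OC1=C[C@@H](C)[C@@H]2OC(C)(C)O[C@@H]2C1 | intermediate
8 | (4S,5R)-4,5-(isopropylidenedioxy)-3-methylcyclohex-2-en-1-one | O=C1C=C(C)[C@@H]2OC(C)(C)O[C@@H]2C1 | intermediate
9 | (4S,5R)-2-iodo-4,5-(isopropylidenedioxy)-3-methylcyclohex-2-en-1-one | O=C1C(I)=C(C)[C@@H]2OC(C)(C)O[C@@H]2C1 | intermediate
10 | allyltributylstannane | C=CC[Sn](CCCC)(CCCC)CCCC | starting material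
11 | (4S,5R)-2-allyl-4,5-(isopropylidenedioxy)-3-methylcyclohex-2-en-1-one | O=C1C(CC=C)=C(C)[C@@H]2OC(C)(C)O[C@@H]2C1 | intermediate
12 | (4S,5R)-2-allyl-4,5-dihydroxy-3-methylcyclohex-2-en-1-one | O=C1C(CC=C)=C(C)[C@H](O)[C@H](O)C1 | intermediate
13 | (4S,5R)-2-allyl-5-(tert-butyldimethylsilyloxy)-4-hydroxy-3-methylcyclohex-2-en-1-one | O=C1C(CC=C)=C(C)[C@H](O)[C@H](O[Si](C)(C)C(C)(C)C)C1 | intermediate
14 | ethyl vinyl ether | C=COCC | starting material
15 | N-bromosuccinimide | O=C1CCC(=O)N1Br | starting material
16 | O9 bromoacetal of 13 (acetal carbon epimers) | O=C1C(CC=C)=C(C)[C@H](OC(CBr)OCC)[C@H](O[Si](C)(C)C(C)(C)C)C1 | intermediate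
17 | cis-fused bicyclic acetal ketone, 5β-allyl, 8α-OTBS, 10β-methyl (C2 epimers) | O=C1[C@@H](CC=C)[C@]2(C)CC(OCC)O[C@@H]2[C@H](O[Si](C)(C)C(C)(C)C)C1 | intermediate
18 | allyl iodide | C=CCI | starting material
19 | lithium C6=C7 enolate of 17 | [Li]OC1=C[C@@H](O[Si](C)(C)C(C)(C)C)[C@H]2OC(OCC)C[C@@]2(C)[C@@H]1CC=C | intermediate (not isolated)
20 | 5β,7β-diallyl bicyclic acetal ketone | O=C1[C@@H](CC=C)[C@]2(C)CC(OCC)O[C@@H]2[C@H](O[Si](C)(C)C(C)(C)C)[C@H]1CC=C | intermediate
21 | 6β-alcohol of 20 | O[C@H]1[C@@H](CC=C)[C@]2(C)CC(OCC)O[C@@H]2[C@H](O[Si](C)(C)C(C)(C)C)[C@H]1CC=C | intermediate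
22 | isobutyryl chloride | CC(C)C(=O)Cl | starting material
23 | 6β-isobutyrate of 21 | CC(C)C(=O)O[C@H]1[C@@H](CC=C)[C@]2(C)CC(OCC)O[C@@H]2[C@H](O[Si](C)(C)C(C)(C)C)[C@H]1CC=C | intermediate
24 | lactol diol (2-hydroxytetrahydrofuran on O9, 8α-OH free) | CC(C)C(=O)O[C@H]1[C@@H](CC=C)[C@]2(C)CC(O)O[C@@H]2[C@H](O)[C@H]1CC=C | intermediate
25 | (1S)-1-chloro lactol | CC(C)C(=O)O[C@H]1[C@@H](CC=C)[C@]2(C)[C@H](Cl)C(O)O[C@@H]2[C@H](O)[C@H]1CC=C | intermediate (not isolated)
26 | (1S)-chlorohydrin triol | CC(C)C(=O)O[C@H]1[C@@H](CC=C)[C@](C)([C@H](Cl)CO)[C@H](O)[C@H](O)[C@H]1CC=C | intermediate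
27 | (1R)-oxirane, 5β,7β-diallyl, 8α,9α-diol | CC(C)C(=O)O[C@H]1[C@@H](CC=C)[C@](C)([C@@H]2CO2)[C@H](O)[C@H](O)[C@H]1CC=C | intermediate
28 | bis(1,2,4-trioxolane) of 27 | CC(C)C(=O)O[C@H]1[C@@H](CC2OCOO2)[C@](C)([C@@H]2CO2)[C@H](O)[C@H](O)[C@H]1CC1OCOO1 | intermediate (not isolated)
29 | aldehyde lactol (C5 arm CH2CHO, C7 arm as trans-fused γ-lactol on O8) | C1C(O)O[C@@H]2[C@@H]1[C@@H](OC(=O)C(C)C)[C@@H](CC=O)[C@](C)([C@@H]1CO1)[C@@H]2O | intermediate
30 | dimethylmethyleneiminium iodide (Eschenmoser's salt) | C=[N+](C)C.[I-] | starting material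
31 | bis(dimethylaminomethyl) Mannich base of 29 | CN(C)CC1C(O)O[C@@H]2[C@@H]1[C@@H](OC(=O)C(C)C)[C@@H](C(CN(C)C)C=O)[C@](C)([C@@H]1CO1)[C@@H]2O | intermediate (not isolated)
32 | α-methylene lactol carrying the C5 acrolein | C=C1C(O)O[C@@H]2[C@@H]1[C@@H](OC(=O)C(C)C)[C@@H](C(=C)C=O)[C@](C)([C@@H]1CO1)[C@@H]2O | intermediate
33 | CNP0496100.1 | C=C1C(=O)O[C@@H]2[C@@H]1[C@@H](OC(=O)C(C)C)[C@@H](C(=C)C=O)[C@](C)([C@@H]1CO1)[C@@H]2O | target

**Step count**

Total: 21 steps. Longest linear sequence: 21 steps (fully linear from 1).

**Steps most likely to fail**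

Step 17. The risk is insufficient catalyst control over the chlorination face next to the quaternary C10 stereocentre, or slow enamine formation because the aldehyde is held as a lactol. The fallback sets out from 24 and returns at 27, replacing chlorination/inversion by oxygenation with retention. L-Proline (20 mol %) and nitrosobenzene in DMSO should convert 24, through the hydrogen-bond-directed O-nitroso aldol reaction, into the (1R)-anilinooxy lactol F1. NaBH4 added to the same flask gives the anilinooxy triol F2, and Zn in AcOH cleaves the N–O bond to give the tetraol F3. TsCl in pyridine at 0 °C sulfonylates the primary C2 hydroxyl to give the primary tosylate F4. K2CO3 in MeOH then closes the oxirane from the C1 alkoxide, with retention at C1, to give 27.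

Step 10. The risk is poor site selectivity between the O8 and O9 hydroxyls, or silyl migration between them. The fallback sets out from 12 and returns at 13, and uses stereoelectronic rather than steric differentiation. Trimethyl orthoformate with PPTS gives the cyclic orthoformate F5. Brief treatment with aqueous AcOH opens it to the pseudoaxial ester, the 9-O-formate F6. TBSOTf and 2,6-lutidine at −78 °C silylate O8 to give the formate silyl ether F7, and KHCO3 in aqueous MeOH removes the formate to give 13.

Step 13. The risk is β-elimination of the C8 silyloxy group from the enolate on warming, and proton transfer between product and enolate leading to double allylation. The fallback sets out from 17 and returns at 20, moving the C–C bond formation to neutral conditions. Enolate 19 is O-acylated at −78 °C with allyl chloroformate to give the allyl enol carbonate F8. Pd(PPh3)4 (zerovalent palladium) in THF at rt then triggers the decarboxylative Tsuji allylation, which delivers the allyl group to C7 and gives 20.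

**Further compounds**

F1 | step 17 | (1R)-anilinooxy lactol | CC(C)C(=O)O[C@H]1[C@@H](CC=C)[C@]2(C)[C@@H](ONc3ccccc3)C(O)O[C@@H]2[C@H](O)[C@H]1CC=C
F2 | step 17 | anilinooxy triol | CC(C)C(=O)O[C@H]1[C@@H](CC=C)[C@](C)([C@@H](ONc2ccccc2)CO)[C@H](O)[C@H](O)[C@H]1CC=C
F3 | step 17 | tetraol | CC(C)C(=O)O[C@H]1[C@@H](CC=C)[C@](C)([C@@H](O)CO)[C@H](O)[C@H](O)[C@H]1CC=C
F4 | step 17 | primary tosylate | CC(C)C(=O)O[C@H]1[C@@H](CC=C)[C@](C)([C@@H](O)COS(=O)(=O)c2ccc(C)cc2)[C@H](O)[C@H](O)[C@H]1CC=C
F5 | step 10 | cyclic orthoformate | O=C1C(CC=C)=C(C)[C@@H]2OC(OC)O[C@@H]2C1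
F6 | step 10 | 9-O-formate | O=C1C(CC=C)=C(C)[C@H](OC=O)[C@H](O)C1
F7 | step 10 | formate silyl ether | O=C1C(CC=C)=C(C)[C@H](OC=O)[C@H](O[Si](C)(C)C(C)(C)C)C1
F8 | step 13 | allyl enol carbonate | C=CCOC(=O)OC1=C[C@@H](O[Si](C)(C)C(C)(C)C)[C@H]2OC(OCC)C[C@@]2(C)[C@@H]1CC=C
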